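**Assumption:** read from the SMILES, the target is 1R,4S,7R,7aS in the core and 6R in the acyl chain; core atoms are called C1–C7a (indene numbering) throughout, including in the monocyclic precursors.

## Retrosynthetic overview

1. Last operations: C7 tert-butyl ester to acid, allylic bromide to enal, and the 2-(bromomethyl)allyl group put on C1 by alkylating the cyclopentenone α'-enolate.
2. C4 ester: esterification of the 4β-alcohol with (2E,4E,6R)-4,6-dimethylocta-2,4-dienoic acid (tiglic acid, asymmetric hydrogenation, Wittig, Horner–Wadsworth–Emmons); the 4β-OH comes from a vinylogous Rubottom oxidation.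
3. C7 stereocentre: conjugate reduction of a C6=C7 enoate while the enone is masked as its silyl dienol ether.
4. Five-membered ring (formed second): hydration of a C7a propargyl group and aldol condensation onto the ring ketone.
5. C7a quaternary centre (key step): enantioselective phase-transfer α-propargylation of an achiral 2-methyl-3-oxocyclohexene ester; the six-membered ring comes preformed from 2-methylcyclohexane-1,3-dione (triflate, carbonylation).

## Route

**Step 1**
Reactants: 1 2-methylcyclohexane-1,3-dione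
Product: 2 2-methyl-3-oxocyclohex-1-en-1-yl trifluoromethanesulfonate
Conditions: Tf2O, pyridine, CH2Cl2, −78 → 0 °C
Reagents that add atoms: triflic anhydride, O=S(=O)(OS(=O)(=O)C(F)(F)F)C(F)(F)F
Why: O-sulfonylation of the enol form of the cyclic 1,3-dione (enol triflate formation) gives the vinyl triflate, with no stereocentre involved.

**Step 2**
Reactants: 2 2-methyl-3-oxocyclohex-1-en-1-yl trifluoromethanesulfonate
Product: 3 tert-butyl 2-methyl-3-oxocyclohex-1-ene-1-carboxylate
Conditions: Pd(OAc)2 (5 mol %), Xantphos, CO (1 atm), t-BuOH, i-Pr2NEt, DMF, 70 °C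
Reagents that add atoms: carbon monoxide, [C-]#[O+]; tert-butanol, CC(C)(C)O
Why: Palladium-catalysed alkoxycarbonylation of the electron-poor vinyl triflate (oxidative addition, CO insertion, alcoholysis) installs the C7 carboxyl carbon as a base-stable, acid-labile ester on an achiral enone.

**Step 3**
Reactants: 3 tert-butyl 2-methyl-3-oxocyclohex-1-ene-1-carboxylate
Product: 4 tert-butyl (6S)-6-methyl-5-oxo-6-(prop-2-yn-1-yl)cyclohex-1-ene-1-carboxylate
Conditions: propargyl bromide, chiral N-spiro bis(binaphthyl) quaternary ammonium bromide with 3,4,5-trifluorophenyl groups (3 mol %, antipode chosen for 6S), CsOH·H2O, toluene, −30 °C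
Reagents that add atoms: propargyl bromide, C#CCBr
Why: Proposed new method: enantioselective phase-transfer deconjugative α-alkylation of a cyclic α-methyl enone, in which interfacial γ-deprotonation at C6 by CsOH gives the extended dienolate, the C2-symmetric ammonium cation holds it as a tight ion pair, and propargyl bromide attacks the α-carbon C7a (largest HOMO coefficient, and attack there leaves C6=C7 conjugated to the ester) on one enantioface only to create the quaternary stereocentre; the closest known reaction type is the asymmetric phase-transfer alkylation of α-substituted cyclic β-keto esters and 2-substituted indanones or tetralones to α-quaternary ketones.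

**Step 4**
Reactants: 4 tert-butyl (6S)-6-methyl-5-oxo-6-(prop-2-yn-1-yl)cyclohex-1-ene-1-carboxylate
Product: 6 tert-butyl (7aR)-7a-methyl-2-oxo-2,4,5,7a-tetrahydro-1H-indene-7-carboxylate, via diketone 5 (not isolated)
Conditions: Ph3PAuNTf2 (2 mol %), 1,4-dioxane/H2O, 60 °C; then KOH, MeOH, rt
Reagents that add atoms: water, O
Why: Carbonyl-assisted Markovnikov hydration of the terminal alkyne gives the 1,4-diketone, whose intramolecular aldol condensation (methyl ketone onto the ring ketone, the only mode that can dehydrate) closes the cyclopentenone, while the quaternary C7a cannot epimerise (its descriptor changes to R only through CIP ranking).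

**Step 5**
Reactants: 6 tert-butyl (7aR)-7a-methyl-2-oxo-2,4,5,7a-tetrahydro-1H-indene-7-carboxylate
Product: 8 tert-butyl (7R,7aS)-2-{[tert-butyl(dimethyl)silyl]oxy}-7a-methyl-5,6,7,7a-tetrahydro-1H-indene-7-carboxylate, via silyl dienol ether 7 (not isolated)
Conditions: TBSOTf, Et3N, CH2Cl2, 0 °C; solvent change to toluene; Cu(OAc)2·H2O (5 mol %), 1,2-(Ph2P)2C6H4 (5 mol %), (EtO)2MeSiH, t-BuOH, rt
Reagents that add atoms: tert-butyldimethylsilyl triflate, CC(C)(C)[Si](C)(C)OS(=O)(=O)C(F)(F)F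
Why: Soft enolisation gives the extended silyl dienol ether, which masks the enone so that copper hydride conjugate reduction touches only the C6=C7 enoate, and protonation of the copper enolate at C7 from the face opposite the pseudo-axial C7a methyl sets 7R (ester cis to the methyl).

**Step 6**
Reactants: 8 tert-butyl (7R,7aS)-2-{[tert-butyl(dimethyl)silyl]oxy}-7a-methyl-5,6,7,7a-tetrahydro-1H-indene-7-carboxylate
Product: 9 tert-butyl (4S,7R,7aS)-4-hydroxy-7a-methyl-2-oxo-2,4,5,6,7,7a-hexahydro-1H-indene-7-carboxylate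
Conditions: mCPBA, CH2Cl2, −20 → 0 °C; aq. Na2S2O3/NaHCO3 work-up
Reagents that add atoms: mCPBA, OOC(=O)c1cccc(Cl)c1
Why: Vinylogous Rubottom oxidation, in which the peracid attacks the γ-carbon C4 of the dienol ether axially on the β face through a chair-like transition state (the same preference that gives 6β-alcohols from steroidal 3,5-dienol ethers), sets 4S and regenerates the enone.

**Step 7**
Reactants: 10 (2E)-2-methylbut-2-enoic acid (tiglic acid)
Product: 11 (2R)-2-methylbutanoic acid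
Conditions: H2 (4 atm), Ru(OAc)2[(R)-H8-BINAP] (0.5 mol %), MeOH, 20 °C
Reagents that add atoms: none
Why: Carboxylate-directed asymmetric hydrogenation of an α,β-unsaturated acid with the ruthenium bisphosphine catalyst (antipode of the one that gives the S acid) sets the 2R centre from an achiral acid.

**Step 8**
Reactants: 11 (2R)-2-methylbutanoic acid
Product: 12 (2R)-2-methylbutan-1-ol
Conditions: LiAlH4, Et2O, 0 °C → rt
Reagents that add atoms: none
Why: Hydride reduction of the acid to the primary alcohol leaves the stereocentre untouched.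

**Step 9**
Reactants: 12 (2R)-2-methylbutan-1-ol
Product: 14 (2E,4R)-2,4-dimethylhex-2-enal, via (2R)-2-methylbutanal 13 (not isolated)
Conditions: TEMPO (10 mol %), PhI(OAc)2, CH2Cl2, rt; then Ph3P=C(CH3)CHO, toluene, 80 °C
Reagents that add atoms: 2-(triphenylphosphoranylidene)propanal, CC(C=O)=P(c1ccccc1)(c1ccccc1)c1ccccc1
Why: Oxoammonium oxidation followed by in situ Wittig olefination with the stabilised ylide (E-selective) avoids isolating the volatile, epimerisable α-branched aldehyde.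

**Step 10**
Reactants: 14 (2E,4R)-2,4-dimethylhex-2-enal
Product: 15 (2E,4E,6R)-4,6-dimethylocta-2,4-dienoic acid
Conditions: (EtO)2P(O)CH2CO2H, n-BuLi (2 equiv), THF, −78 °C; then 14, −78 → 0 °C; 1 M HCl
Reagents that add atoms: diethylphosphonoacetic acid, CCOP(=O)(CC(=O)O)OCC
Why: Horner–Wadsworth–Emmons olefination with the phosphonoacetate dianion gives the E acid directly at low temperature, so the allylic stereocentre is not disturbed.

**Step 11**
Reactants: 9 tert-butyl (4S,7R,7aS)-4-hydroxy-7a-methyl-2-oxo-2,4,5,6,7,7a-hexahydro-1H-indene-7-carboxylate; 15 (2E,4E,6R)-4,6-dimethylocta-2,4-dienoic acid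
Product: 16 tert-butyl (4S,7R,7aS)-4-{[(2E,4E,6R)-4,6-dimethylocta-2,4-dienoyl]oxy}-7a-methyl-2-oxo-2,4,5,6,7,7a-hexahydro-1H-indene-7-carboxylate
Conditions: DCC, DMAP, CH2Cl2, 0 °C → rt
Reagents that add atoms: none
Why: Steglich esterification acylates the axial allylic alcohol with retention at C4, the C7 carboxyl being blocked as its tert-butyl ester so that it cannot lactonise or compete.

**Step 12**
Reactants: 16 tert-butyl (4S,7R,7aS)-4-{[(2E,4E,6R)-4,6-dimethylocta-2,4-dienoyl]oxy}-7a-methyl-2-oxo-2,4,5,6,7,7a-hexahydro-1H-indene-7-carboxylate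
Product: 18 tert-butyl (1R,4S,7R,7aS)-1-[2-(bromomethyl)prop-2-en-1-yl]-4-{[(2E,4E,6R)-4,6-dimethylocta-2,4-dienoyl]oxy}-7a-methyl-2-oxo-2,4,5,6,7,7a-hexahydro-1H-indene-7-carboxylate, via lithium enolate 17 (not isolated)
Conditions: LiN(SiMe3)2, THF, −78 °C; then 3-bromo-2-(bromomethyl)prop-1-ene (5 equiv), DMPU, −78 → −30 °C
Reagents that add atoms: 3-bromo-2-(bromomethyl)prop-1-ene, C=C(CBr)CBr
Why: Kinetic α'-deprotonation gives the cross-conjugated enolate, which is alkylated on the β face (the α face is blocked by the C7 methine and its ester) to give 1R, which is also the thermodynamically preferred C1 epimer because a C1 α-substituent would clash with the C7 ester.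

**Step 13**
Reactants: 18 tert-butyl (1R,4S,7R,7aS)-1-[2-(bromomethyl)prop-2-en-1-yl]-4-{[(2E,4E,6R)-4,6-dimethylocta-2,4-dienoyl]oxy}-7a-methyl-2-oxo-2,4,5,6,7,7a-hexahydro-1H-indene-7-carboxylate
Product: 19 tert-butyl (1R,4S,7R,7aS)-4-{[(2E,4E,6R)-4,6-dimethylocta-2,4-dienoyl]oxy}-1-(2-formylprop-2-en-1-yl)-7a-methyl-2-oxo-2,4,5,6,7,7a-hexahydro-1H-indene-7-carboxylate
Conditions: N-methylmorpholine N-oxide (5 equiv), MeCN, rt
Reagents that add atoms: N-methylmorpholine N-oxide, C[N+]1([O-])CCOCC1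
Why: Amine N-oxide oxidation of the allylic bromide (O-alkylation of the N-oxide, then elimination, Kornblum/Ganem type) gives the enal under non-basic conditions that leave the esters and C1 alone.

**Step 14**
Reactants: 19 tert-butyl (1R,4S,7R,7aS)-4-{[(2E,4E,6R)-4,6-dimethylocta-2,4-dienoyl]oxy}-1-(2-formylprop-2-en-1-yl)-7a-methyl-2-oxo-2,4,5,6,7,7a-hexahydro-1H-indene-7-carboxylate
Product: 20 (1R,4S,7R,7aS)-4-{[(2E,4E,6R)-4,6-dimethylocta-2,4-dienoyl]oxy}-1-(2-formylprop-2-en-1-yl)-7a-methyl-2-oxo-2,4,5,6,7,7a-hexahydro-1H-indene-7-carboxylic acid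
Conditions: CF3CO2H, CH2Cl2, 0 °C
Reagents that add atoms: none
Why: Acidolysis of the tert-butyl ester (loss of isobutene) frees the C7 acid without touching the allylic dienoate, enone or enal, and C1 stays in its favoured configuration.

## Compound list

1 | 2-methylcyclohexane-1,3-dione | CC1C(=O)CCCC1=O | starting material
2 | 2-methyl-3-oxocyclohex-1-en-1-yl trifluoromethanesulfonate | CC1=C(OS(=O)(=O)C(F)(F)F)CCCC1=O | intermediate
3 | tert-butyl 2-methyl-3-oxocyclohex-1-ene-1-carboxylate | CC1=C(C(=O)OC(C)(C)C)CCCC1=O | intermediate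
4 | tert-butyl (6S)-6-methyl-5-oxo-6-(prop-2-yn-1-yl)cyclohex-1-ene-1-carboxylate | C#CC[C@]1(C)C(=O)CCC=C1C(=O)OC(C)(C)C | intermediate
5 | tert-butyl (6S)-6-methyl-5-oxo-6-(2-oxopropyl)cyclohex-1-ene-1-carboxylate | CC(=O)C[C@]1(C)C(=O)CCC=C1C(=O)OC(C)(C)C | intermediate (not isolated)
6 | tert-butyl (7aR)-7a-methyl-2-oxo-2,4,5,7a-tetrahydro-1H-indene-7-carboxylate | O=C1C[C@@]2(C)C(C(=O)OC(C)(C)C)=CCCC2=C1 | intermediate
7 | tert-butyl (7aR)-2-{[tert-butyl(dimethyl)silyl]oxy}-7a-methyl-5,7a-dihydro-1H-indene-7-carboxylate | CC(C)(C)[Si](C)(C)OC1=CC2=CCC=C(C(=O)OC(C)(C)C)[C@]2(C)C1 | intermediate (not isolated)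
8 | tert-butyl (7R,7aS)-2-{[tert-butyl(dimethyl)silyl]oxy}-7a-methyl-5,6,7,7a-tetrahydro-1H-indene-7-carboxylate | CC(C)(C)[Si](C)(C)OC1=CC2=CCC[C@@H](C(=O)OC(C)(C)C)[C@]2(C)C1 | intermediate
9 | tert-butyl (4S,7R,7aS)-4-hydroxy-7a-methyl-2-oxo-2,4,5,6,7,7a-hexahydro-1H-indene-7-carboxylate | C1C(=O)C=C2[C@@H](O)CC[C@@H](C(=O)OC(C)(C)C)[C@@]21C | intermediate
10 | (2E)-2-methylbut-2-enoic acid (tiglic acid) | C/C=C(\C)C(=O)O | starting material
11 | (2R)-2-methylbutanoic acid | CC[C@@H](C)C(=O)O | intermediate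
12 | (2R)-2-methylbutan-1-ol | CC[C@@H](C)CO | intermediate
13 | (2R)-2-methylbutanal | CC[C@@H](C)C=O | intermediate (not isolated)
14 | (2E,4R)-2,4-dimethylhex-2-enal | CC[C@@H](C)/C=C(\C)C=O | intermediate
15 | (2E,4E,6R)-4,6-dimethylocta-2,4-dienoic acid | CC[C@@H](C)/C=C(C)/C=C/C(=O)O | intermediate
16 | tert-butyl (4S,7R,7aS)-4-{[(2E,4E,6R)-4,6-dimethylocta-2,4-dienoyl]oxy}-7a-methyl-2-oxo-2,4,5,6,7,7a-hexahydro-1H-indene-7-carboxylate | C1C(=O)C=C2[C@@H](OC(=O)/C=C/C(C)=C/[C@H](C)CC)CC[C@@H](C(=O)OC(C)(C)C)[C@@]21C | intermediate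
17 | lithium (4S,7R,7aS)-7-(tert-butoxycarbonyl)-4-{[(2E,4E,6R)-4,6-dimethylocta-2,4-dienoyl]oxy}-7a-methyl-5,6,7,7a-tetrahydro-4H-inden-2-olate (C1 enolate of 16) | C1=C([O-])C=C2[C@@H](OC(=O)/C=C/C(C)=C/[C@H](C)CC)CC[C@@H](C(=O)OC(C)(C)C)[C@@]21C.[Li+] | intermediate (not isolated)
18 | tert-butyl (1R,4S,7R,7aS)-1-[2-(bromomethyl)prop-2-en-1-yl]-4-{[(2E,4E,6R)-4,6-dimethylocta-2,4-dienoyl]oxy}-7a-methyl-2-oxo-2,4,5,6,7,7a-hexahydro-1H-indene-7-carboxylate | BrCC(=C)C[C@H]1C(=O)C=C2[C@@H](OC(=O)/C=C/C(C)=C/[C@H](C)CC)CC[C@@H](C(=O)OC(C)(C)C)[C@@]21C | intermediate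
19 | tert-butyl (1R,4S,7R,7aS)-4-{[(2E,4E,6R)-4,6-dimethylocta-2,4-dienoyl]oxy}-1-(2-formylprop-2-en-1-yl)-7a-methyl-2-oxo-2,4,5,6,7,7a-hexahydro-1H-indene-7-carboxylate | C=C(C=O)C[C@H]1C(=O)C=C2[C@@H](OC(=O)/C=C/C(C)=C/[C@H](C)CC)CC[C@@H](C(=O)OC(C)(C)C)[C@@]21C | intermediate
20 | (1R,4S,7R,7aS)-4-{[(2E,4E,6R)-4,6-dimethylocta-2,4-dienoyl]oxy}-1-(2-formylprop-2-en-1-yl)-7a-methyl-2-oxo-2,4,5,6,7,7a-hexahydro-1H-indene-7-carboxylic acid | C=C(C=O)C[C@H]1C(=O)C=C2[C@@H](OC(=O)/C=C/C(C)=C/[C@H](C)CC)CC[C@@H](C(=O)O)[C@@]21C | target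

## Step count and risks

Total step count: 14. Longest linear sequence: 10 (steps 1–6 and 11–14; steps 7–10 make the acid 15).

**Risk at step 3 (the proposed new method).** The enone γ-hydrogens are only weakly acidic for phase-transfer conditions, and α- versus γ- or O-alkylation and the enantioselectivity are untested. The fallback uses established palladium chemistry and sets out from 3. The thermodynamic potassium dienolate (KH, THF) is trapped on oxygen with allyl chloroformate to give tert-butyl 6-methyl-5-{[(prop-2-en-1-yloxy)carbonyl]oxy}cyclohexa-1,5-diene-1-carboxylate F1. Decarboxylative asymmetric allylic alkylation of this allyl enol carbonate (Pd2(dba)3, (R)-t-Bu-PHOX or its antipode as needed for 6S, toluene, rt) gives tert-butyl (6S)-6-methyl-5-oxo-6-(prop-2-en-1-yl)cyclohex-1-ene-1-carboxylate F2. Tsuji–Wacker oxidation (PdCl2, CuCl, O2, DMF/H2O) turns the allyl group into the methyl ketone and comes back to the route at diketone 5, which is cyclised with KOH to 6 as in step 4.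

**Risk at step 5.** The copper hydride may not discriminate cleanly, the silyl dienol ether may not survive, or protonation at C7 may be unselective. The fallback removes the enone by reduction instead of masking it and sets out from 6. Luche reduction (NaBH4, CeCl3·7H2O, MeOH, −40 °C) gives tert-butyl (7aR)-2-hydroxy-7a-methyl-2,4,5,7a-tetrahydro-1H-indene-7-carboxylate F3 as a mixture at C2. Conjugate reduction of its enoate, now the only Michael acceptor, with the same Cu(OAc)2·H2O/bisphosphine/(EtO)2MeSiH/t-BuOH system gives tert-butyl (7R,7aS)-2-hydroxy-7a-methyl-2,4,5,6,7,7a-hexahydro-1H-indene-7-carboxylate F4. MnO2 in CH2Cl2 reoxidises the allylic alcohol to tert-butyl (7R,7aS)-7a-methyl-2-oxo-2,4,5,6,7,7a-hexahydro-1H-indene-7-carboxylate F5, and TBSOTf/Et3N then returns to the route at 8.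

**Risk at step 12.** Enolisation next to the quaternary centre in a molecule that carries two esters, and over-alkylation by the dibromide, may lower the yield. The fallback builds the side chain by conjugate addition and sets out from 16. LiN(SiMe3)2 and Me3SiCl (THF, −78 °C) give tert-butyl (4S,7R,7aS)-4-{[(2E,4E,6R)-4,6-dimethylocta-2,4-dienoyl]oxy}-7a-methyl-2-[(trimethylsilyl)oxy]-5,6,7,7a-tetrahydro-4H-indene-7-carboxylate F6. Mukaiyama–Michael addition to acrolein (BF3·OEt2, CH2Cl2, −78 °C) gives tert-butyl (1R,4S,7R,7aS)-4-{[(2E,4E,6R)-4,6-dimethylocta-2,4-dienoyl]oxy}-7a-methyl-2-oxo-1-(3-oxopropyl)-2,4,5,6,7,7a-hexahydro-1H-indene-7-carboxylate F7. Amine-catalysed α-methylenation of this aldehyde (aqueous CH2O, pyrrolidine, propionic acid, i-PrOH, 45 °C) comes back to the route at 19.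

## Further compounds

F1 | step 3 | tert-butyl 6-methyl-5-{[(prop-2-en-1-yloxy)carbonyl]oxy}cyclohexa-1,5-diene-1-carboxylate | C=CCOC(=O)OC1=C(C)C(C(=O)OC(C)(C)C)=CCC1
F2 | step 3 | tert-butyl (6S)-6-methyl-5-oxo-6-(prop-2-en-1-yl)cyclohex-1-ene-1-carboxylate | C=CC[C@]1(C)C(=O)CCC=C1C(=O)OC(C)(C)C
F3 | step 5 | tert-butyl (7aR)-2-hydroxy-7a-methyl-2,4,5,7a-tetrahydro-1H-indene-7-carboxylate (C2 epimers) | OC1C=C2CCC=C(C(=O)OC(C)(C)C)[C@]2(C)C1
F4 | step 5 | tert-butyl (7R,7aS)-2-hydroxy-7a-methyl-2,4,5,6,7,7a-hexahydro-1H-indene-7-carboxylate (C2 epimers) | OC1C=C2CCC[C@@H](C(=O)OC(C)(C)C)[C@]2(C)C1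
F5 | step 5 | tert-butyl (7R,7aS)-7a-methyl-2-oxo-2,4,5,6,7,7a-hexahydro-1H-indene-7-carboxylate | O=C1C=C2CCC[C@@H](C(=O)OC(C)(C)C)[C@]2(C)C1
F6 | step 12 | tert-butyl (4S,7R,7aS)-4-{[(2E,4E,6R)-4,6-dimethylocta-2,4-dienoyl]oxy}-7a-methyl-2-[(trimethylsilyl)oxy]-5,6,7,7a-tetrahydro-4H-indene-7-carboxylate | C1=C(O[Si](C)(C)C)C=C2[C@@H](OC(=O)/C=C/C(C)=C/[C@H](C)CC)CC[C@@H](C(=O)OC(C)(C)C)[C@@]21C
F7 | step 12 | tert-butyl (1R,4S,7R,7aS)-4-{[(2E,4E,6R)-4,6-dimethylocta-2,4-dienoyl]oxy}-7a-methyl-2-oxo-1-(3-oxopropyl)-2,4,5,6,7,7a-hexahydro-1H-indene-7-carboxylate | O=CCC[C@H]1C(=O)C=C2[C@@H](OC(=O)/C=C/C(C)=C/[C@H](C)CC)CC[C@@H](C(=O)OC(C)(C)C)[C@@]21C
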